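All runs stem from a simulated flask for an exercise, noise included.

The south-east run, charged with 0.800 M Sub, had turned 62.2 % of it into Prd by 12 min, and the east run, with 0.320 M Sub and the same Cat, had turned 62.2 %. The problem stands as follows.

| flask | Sub | Cat | Prd | time |
|---|---|---|---|---|
| south-east | 0.800 M | 0.0640 M |  |  |
| east | 0.320 M | 0.0640 M |  |  |
| south-west | 0.800 M | 0.130 M |  |  |
| north | 0.800 M | 0.0640 M | 0.400 M |  |
| south | 0.200 M | 0.0640 M |  | 12 min |

| south-east run: time / min | south-east run: [Prd] / M | east run: time / min | east run: [Prd] / M | south-west run: time / min | south-west run: [Prd] / M | north run: time / min | north run: [Prd] / M |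
|---|---|---|---|---|---|---|---|
| 0.91 | 0.101 | 0.91 | 0.043 | 0.91 | 0.191 | 0.91 | 0.496 |
| 2.8 | 0.259 | 2.8 | 0.108 | 2.8 | 0.422 | 2.8 | 0.652 |
| 5.3 | 0.382 | 5.3 | 0.149 | 5.3 | 0.558 | 5.3 | 0.773 |
| 8.4 | 0.460 | 8.4 | 0.190 | 8.4 | 0.621 | 8.4 | 0.835 |
| 12 | 0.498 | 12 | 0.199 | 12 | 0.625 | 12 | 0.873 |

(scatter of a reading: 0.004 M)

- Overall: Sub -> Prd, with Cat as catalyst.
- Constant volume, constant temperature.
- An order is taken over about fifteen percent of the charge, up and down.

* the exponent of [Sub] in the starting rate at the charge of the south-east run (at the point where two percent of the Sub have become Prd) (one fixed amount of Prd, the same in the runs compared)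
* the exponent of [Cat] in the starting rate at the charge of the south-east run (at the point where two percent of the Sub have become Prd)
* Prd in the south run at 12 min, as a share of the Sub charged

Cutting the Sub charge by a factor of 2.50 cut the Prd read at 12 min by a factor of 2.50. Earlier in the two runs the shares also lie close, 47.8 % against 46.6 % at 5.3 min, a gap no wider than the scatter of one east reading, 1.25 % of its charge. At fixed Cat these two runs therefore behave as pseudo-first-order in Sub, and one number can be frozen: the end share s, the Prd present at 12 min as a fraction of the Sub charged at this Cat, whose plain mean over the two runs is 62.2 %. The south run has the same Cat and 0.200 M Sub, so s gives 0.124 M Prd at 12 min.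

The weak link is that plain mean, which gives the east share the same weight as the south-east share, although a reading of equal scatter weighs more against the smaller east charge. Pooling the Prd of both runs over their summed charges gives 62.2 %, with a scatter of 0.505 %. The south charge lies lower than either run, so this figure is carried there on the frozen share.

The forecast gave exponents of 0.96 for Sub and 1 for Cat and a south share of 62.5 %, between 60.5 % and 64.5 %, a little above the pooled figure, and it read the runs thus: “The reaction is therefore close to first order in Sub”.

The flask gives exponents of 1.0 and 1.0, and the south run reaches 62.9 %, which is 0.70 percentage points above s.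

Cat + Sub → Prd + Cat (2.376 /M/min); Sub → Z (0.05676 /min); Prd → J (0.007380 /min) Throughout the south run Sub left by two paths at once, to Prd at 0.152 /min and to Z at 0.0568 /min, with Cat returned by each turnover, while Prd already made passed to J at 0.00738 /min. Laid on the north run, s gives 0.898 M at 12 min against the reading of 0.873 M, and over those minutes the added 0.400 M Prd loses 0.0339 M to J.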